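**Plan**
- **Cuts (labdane numbering; ring A = C1–C5, C10; ring B = C5–C10).** The retrosynthesis cuts C13=C14 (olefination), then C9–C11 and C8–CH3 (conjugate addition and enolate methylation on a ring B dienone). It then cuts C4–C5 and reconnects C2 to C7, which gives a bicyclo[2.2.2]octene.
- **Enabling feature.** C4 and C10 are quaternary, 1,3-related through C5 in ring A, and carry syn (β) methyl groups. If C10 is a bridgehead and C4 the terminus of an E-trisubstituted alkene, a boat-locked [3,3] shift sets this relation. Ring B is the carbocycle of 4-methylanisole with its oxygen on C7.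
- **Forward order.** Ring B comes first (Birch reduction) and is bridged by C1–C2 in a Diels–Alder reaction. C3, C4, C18 and the prenyl end are then added by Grignard addition, Johnson–Claisen rearrangement and Wittig olefination. Ring A closes in the oxy-Cope step. After that C5 is inverted, C9 and C8 are substituted, C7 is deoxygenated and the acid chain is completed.
- **Stereochemistry.** The absolute configuration (C10 and the endo C2) comes from the Cu(OTf)2/(S,S)-t-Bu-box Diels–Alder reaction. C4 comes from the E alkene within the boat. C5 forms cis and is reset to trans by Li/NH3 on the Δ5-7-one. The E-enoate comes from the Horner–Wadsworth–Emmons step.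

Key step: step 11

Remark: β is the face of the C10 methyl group. Labdane C7, C2, C1, C10, C5, C6, C8, C9 correspond to bicyclooctene C1, C2, C3, C4, C5, C6, C7, C8. The short-lived centres (carbinol carbon of 10 and 12, C8 of 27 to 29) are carried as epimer mixtures because later steps erase them.

Step 1
Reactants: 1 4-methylanisole
Product: 3 4-methylcyclohex-3-en-1-one, via 1-methoxy-4-methylcyclohexa-1,4-diene 2 (not isolated)
Conditions: Li, NH3(l), THF, t-BuOH, −78 to −33 °C, then NH4Cl; crude 2, (CO2H)2 (cat.), THF/H2O, rt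
Reagents that add atoms: water, O
Why: Birch reduction of the anisole leaves the enol ether and the methyl-substituted alkene in a 1,4-relation, and oxalic acid hydrolyses only the enol ether, so the β,γ-enone should form without conjugation.

Step 2
Reactants: 3 4-methylcyclohex-3-en-1-one
Product: 4 tert-butyl(dimethyl)[(4-methylcyclohexa-1,3-dien-1-yl)oxy]silane
Conditions: TBSOTf, Et3N, CH2Cl2, 0 °C
Reagents that add atoms: tert-butyldimethylsilyl triflate, CC(C)(C)[Si](C)(C)OS(=O)(=O)C(F)(F)F
Why: Soft enolisation (O-silylation with silyl triflate and amine) removes the doubly activated proton between the carbonyl group and the alkene, which gives the linearly conjugated 1-silyloxy-1,3-diene whose termini are the future C7 and C10.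

Step 3
Reactants: 4 silyloxydiene; 5 3-acryloyl-1,3-oxazolidin-2-one
Product: 6 3-{[(1R,2S,4S)-1-(tert-butyldimethylsilyloxy)-4-methylbicyclo[2.2.2]oct-5-en-2-yl]carbonyl}-1,3-oxazolidin-2-one (acyl group endo, syn to C5=C6)
Conditions: Cu(OTf)2 (10 mol %), (S,S)-t-Bu-box [2,2'-(propane-2,2-diyl)bis((4S)-4-tert-butyl-4,5-dihydrooxazole), 11 mol %], 4 Å MS, CH2Cl2, −40 to −10 °C
Reagents that add atoms: 3-acryloyl-1,3-oxazolidin-2-one 5, C=CC(=O)N1CCOC1=O
Why: In this catalytic enantioselective Diels–Alder reaction the silyloxy group directs the acyl-bearing carbon next to C–O ("ortho" rule), secondary orbital overlap places the acyl group endo, and the square-planar chelate of the s-cis imide on divalent copper leaves open only the alkene face remote from the tert-butyl group, which sets C7, C2 and C10 as 1R,2S,4S.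

Step 4
Reactants: 6 Diels–Alder imide
Product: 7 [(1R,2R,4S)-1-(tert-butyldimethylsilyloxy)-4-methylbicyclo[2.2.2]oct-5-en-2-yl]methanol
Conditions: LiBH4, THF, 0 °C to rt
Reagents that add atoms: none
Why: Reductive cleavage of an N-acyloxazolidinone with LiBH4 attacks the exocyclic carbonyl group and needs no base, so the endo centre C2, the silyl ether and the alkene are kept.

Step 5
Reactants: 7 primary alcohol
Product: 8 (1R,2S,4S)-1-(tert-butyldimethylsilyloxy)-4-methylbicyclo[2.2.2]oct-5-ene-2-carbaldehyde
Conditions: Dess–Martin periodinane, CH2Cl2, 0 °C to rt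
Reagents that add atoms: none
Why: Dess–Martin oxidation is neutral and fast, so the α-branched endo aldehyde should form without epimerisation at C2, and β-elimination of the silyloxy group is excluded at a bridgehead.

Step 6
Reactants: 8 aldehyde; 9 isopropenylmagnesium bromide
Product: 10 1-[(1R,2R,4S)-1-(tert-butyldimethylsilyloxy)-4-methylbicyclo[2.2.2]oct-5-en-2-yl]-2-methylprop-2-en-1-ol (carbinol epimers)
Conditions: THF, −78 °C; then H2O
Reagents that add atoms: isopropenylmagnesium bromide 9, C=C(C)[Mg]Br
Why: Grignard 1,2-addition to the aldehyde delivers C4, its methyl group and C18 in one operation, and the new carbinol centre needs no control because both epimers converge in step 7.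

Step 7
Reactants: 10 allylic alcohol; 11 triethyl orthoacetate
Product: 13 ethyl (4E)-5-[(1R,2R,4S)-1-(tert-butyldimethylsilyloxy)-4-methylbicyclo[2.2.2]oct-5-en-2-yl]-4-methylpent-4-enoate, via mixed ketene acetal 12 (not isolated)
Conditions: MeC(OEt)3 (excess), EtCO2H (cat.), 140 °C, EtOH distilled off
Reagents that add atoms: triethyl orthoacetate 11, CC(OCC)(OCC)OCC
Why: In the chair transition state of the Johnson–Claisen rearrangement the bulky bicyclic residue sits equatorial, so both carbinol epimers should give the E-trisubstituted C3=C4 alkene with the methyl group cis to C2.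

Step 8
Reactants: 13 ethyl ester
Product: 14 (4E)-5-[(1R,2R,4S)-1-(tert-butyldimethylsilyloxy)-4-methylbicyclo[2.2.2]oct-5-en-2-yl]-4-methylpent-4-enal
Conditions: i-Bu2AlH (1.05 equiv), CH2Cl2, −78 °C; Rochelle salt
Reagents that add atoms: none
Why: Partial ester reduction with i-Bu2AlH at low temperature stops at the tetrahedral aluminium alkoxide, which releases the aldehyde only on work-up.

Step 9
Reactants: 14 aldehyde; 15 isopropyltriphenylphosphonium iodide
Product: 16 tert-butyl{[(1R,2R,4S)-2-[(1E)-2,6-dimethylhepta-1,5-dien-1-yl]-4-methylbicyclo[2.2.2]oct-5-en-1-yl]oxy}dimethylsilane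
Conditions: 15, n-BuLi, THF, 0 °C; then 14, −78 °C to rt
Reagents that add atoms: isopropyltriphenylphosphonium iodide 15, CC(C)[P+](c1ccccc1)(c1ccccc1)c1ccccc1.[I-]
Why: Wittig olefination with the non-stabilised isopropylidene ylide forms the terminal trisubstituted alkene, which has no E/Z isomers, and the aldehyde has no adjacent stereocentre to lose.

Step 10
Reactants: 16 bridgehead silyl ether
Product: 17 (1R,2R,4S)-2-[(1E)-2,6-dimethylhepta-1,5-dien-1-yl]-4-methylbicyclo[2.2.2]oct-5-en-1-ol (side chain endo)
Conditions: n-Bu4NF, THF, rt to 50 °C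
Reagents that add atoms: none
Why: Fluoride-mediated desilylation frees the bridgehead alcohol, since the tied-back bridgehead keeps this tertiary silyl ether accessible and nothing else in 16 reacts with fluoride.

Step 11
Reactants: 17 2-endo-alkenyl bridgehead alcohol
Product: 20 cis-fused (5β-H) 4β,10β-dimethyl-4α-(4-methylpent-3-enyl)octal-2-en-7-one [(4aS,8R,8aS)-4a,8-dimethyl-8-(4-methylpent-3-en-1-yl)-3,4,4a,5,8,8a-hexahydronaphthalen-2(1H)-one], via potassium alkoxide 18 (not isolated), via potassium enolate 19 (not isolated)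
Conditions: KH, 18-crown-6, THF, 0 to 66 °C; then aq. NH4Cl, −78 °C
Reagents that add atoms: none
Why: KH/18-crown-6 gives the naked bridgehead alkoxide 18, whose oxygen weakens the adjacent C2–C7 bond, and the 1,5-diene C4=C3–C2–C7–C6=C5 reorganises in a concerted [3,3] shift (anionic oxy-Cope rearrangement) to the C6=C7 enolate 19, which is protonated to 20. The closest known reaction type is the anionic oxy-Cope rearrangement of endo-2-alkenylbicyclo[2.2.2]oct-5-en-2-ols to cis-decalenones; here the oxygen sits on the other carbon of the breaking bond, the bridgehead. Ring A (C1–C5, C10) closes through the sigmatropic C4–C5 bond in a six-centre boat array while the C2–C7 bridge opens, so the bicyclo[2.2.2]octene becomes a decalin. C5 is set by the endo side chain, which can reach only the face of C5=C6 that looks at the C1–C2 bridge, and this places H5 cis to the C10 methyl group. C4 is set by the alkene geometry within the boat: the substituent cis to C2 lies over C10 and ends syn to its methyl group, so the E alkene puts CH3 on the β face and the chain on the α face. The step needs the concerted path to beat heterolysis of C2–C7 and cycloreversion, which the rigid endo geometry (termini held close), the strain release of the bridged skeleton and the formation of a stable enolate should secure.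

Step 12
Reactants: 20 cis-octalenone
Product: 21 cis-fused (5β-H) 4β,10β-dimethyl-4α-(4-methylpent-3-enyl)decal-7-one
Conditions: H2 (1 atm), RhCl(PPh3)3 (5 mol %), benzene/EtOH 1:1, rt
Reagents that add atoms: none
Why: Homogeneous hydrogenation with RhCl(PPh3)3 discriminates by substitution, so the cis-disubstituted C2=C3 ring alkene should be saturated while the trisubstituted side-chain alkene and the ketone stay untouched.

Step 13
Reactants: 21 cis-decalone
Product: 23 4β,10β-dimethyl-4α-(4-methylpent-3-enyl)hexal-5,8-dien-7-one (cross-conjugated dienone), via octal-5-en-7-one 22 (not isolated)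
Conditions: IBX (4 equiv), DMSO, 80 °C
Reagents that add atoms: none
Why: IBX dehydrogenates ketones through their enols, and with excess reagent both α,β-positions are oxidised as in the conversion of saturated 3-keto steroids into 1,4-dien-3-ones, which erases the wrong C5 centre and activates C9 at the same time.

Step 14
Reactants: 23 dienone; 24 but-3-enylmagnesium bromide; 25 iodomethane
Product: 27 9α-(but-3-enyl)-4β,8,10β-trimethyl-4α-(4-methylpent-3-enyl)octal-5-en-7-one (C8 epimers), via bromomagnesium dienolate 26 (not isolated)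
Conditions: 24, CuBr·SMe2 (20 mol %), THF, −40 °C; then MeI, DMPU, −40 °C to rt
Reagents that add atoms: but-3-enylmagnesium bromide 24, C=CCC[Mg]Br; iodomethane 25, CI
Why: In this copper-catalysed conjugate addition with enolate methylation only the disubstituted C8=C9 bond accepts the nucleophile, as with steroidal 1,4-dien-3-ones (C5 is fully substituted and flanked by C4 and C10), attack comes anti to the C10 methyl group (9α), and the cross-conjugated enolate 26 can be methylated only at C8.

Step 15
Reactants: 27 Δ5-7-one
Product: 29 trans-fused (5α-H) 9α-(but-3-enyl)-4β,8,10β-trimethyl-4α-(4-methylpent-3-enyl)decal-7-one (C8 epimers), via lithium enolate 28 (not isolated)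
Conditions: Li, NH3(l), THF, t-BuOH (1 equiv), −78 to −33 °C; then NH4Cl
Reagents that add atoms: none
Why: In the dissolving-metal reduction of the enone the β-carbanion at C5 is protonated axially on the α face, which gives the trans-decalone as with 4-en-3-one steroids, while the isolated alkenes are inert.

Step 16
Reactants: 29 trans-decalone
Product: 30 trans-fused 9α-(but-3-enyl)-4β,8,10β-trimethyl-4α-(4-methylpent-3-enyl)-7-(trimethylsilyloxy)octal-7-ene
Conditions: TMSCl, NaI, Et3N, MeCN, rt
Reagents that add atoms: chlorotrimethylsilane, C[Si](C)(C)Cl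
Why: Thermodynamic silyl enol ether formation with iodotrimethylsilane made in situ favours the tetrasubstituted C7=C8 isomer, in line with the enolisation of trans-fused 3-keto steroids away from the ring fusion.

Step 17
Reactants: 30 silyl enol ether
Product: 33 trans-fused 9-(but-3-enyl)-4β,8,10β-trimethyl-4α-(4-methylpent-3-enyl)octal-8-en-7-one, via 8β-phenylselanyl ketone 31 (not isolated), via selenoxide 32 (not isolated)
Conditions: PhSeCl (1.0 equiv), CH2Cl2, −78 °C; then H2O2 (30 %), pyridine, 0 °C to rt
Reagents that add atoms: none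
Why: In this selenenylation and selenoxide syn-elimination PhSeCl should enter C8 axially from the β face, anti to the axial 9α chain, so that the selenoxide is cis to the only hydrogen on C9 and the conjugated tetrasubstituted C8=C9 bond can form.

Step 18
Reactants: 33 tetrasubstituted enone
Product: 34 trans-fused 9-(but-3-enyl)-4β,8,10β-trimethyl-4α-(4-methylpent-3-enyl)octal-8-en-7β-ol
Conditions: i-Bu2AlH, CH2Cl2, −78 °C; Rochelle salt
Reagents that add atoms: none
Why: In the 1,2-reduction of the enone with i-Bu2AlH hydride should come from the open α face (the β face carries the C10 methyl group) and give the 7β-alcohol, a centre that step 19 removes.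

Step 19
Reactants: 34 allylic alcohol
Product: 36 trans-fused 9-(but-3-enyl)-4β,8,10β-trimethyl-4α-(4-methylpent-3-enyl)octal-8-ene, via pyridinium 7β-sulfate 35 (not isolated)
Conditions: SO3·pyridine, THF, 0 °C; then LiAlH4, 0 °C to rt
Reagents that add atoms: none
Why: In this deoxygenation of an allylic alcohol through its sulfate monoester and LiAlH4 hydride displaces the sulfate directly at secondary C7 from the α face, because the SN2' terminus C9 is fully substituted and neopentyl, so the C8=C9 bond stays in place.

Step 20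
Reactants: 36 triene
Product: 37 4-[(4aS,5S,8aS)-2,5,8a-trimethyl-5-(4-methylpent-3-en-1-yl)-3,4,4a,5,6,7,8,8a-octahydronaphthalen-1-yl]butan-2-one
Conditions: PdCl2 (10 mol %), CuCl (1 equiv), O2 (1 atm), DMF/H2O 7:1, rt
Reagents that add atoms: water, O
Why: Wacker–Tsuji oxidation is selective for the terminal alkene and follows Markovnikov regiochemistry, so the methyl ketone forms while the tri- and tetrasubstituted alkenes do not bind to divalent palladium.

Step 21
Reactants: 37 methyl ketone; 38 triethyl phosphonoacetate
Product: 39 ethyl (2E)-3-methyl-5-[(4aS,5S,8aS)-2,5,8a-trimethyl-5-(4-methylpent-3-en-1-yl)-3,4,4a,5,6,7,8,8a-octahydronaphthalen-1-yl]pent-2-enoate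
Conditions: 38, NaH, THF, 0 °C to reflux; chromatography
Reagents that add atoms: triethyl phosphonoacetate 38, CCOC(=O)CP(=O)(OCC)OCC
Why: Horner–Wadsworth–Emmons olefination of the methyl ketone should give mainly the E-enoate (ester trans to the larger CH2 branch), and the minor Z isomer is removed by chromatography.

Step 22
Reactants: 39 ethyl ester
Product: 41 CNP0237483.2, (2E)-3-methyl-5-[(4aS,5S,8aS)-2,5,8a-trimethyl-5-(4-methylpent-3-en-1-yl)-3,4,4a,5,6,7,8,8a-octahydronaphthalen-1-yl]pent-2-enoic acid, via lithium carboxylate 40 (not isolated)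
Conditions: LiOH, THF/MeOH/H2O, 50 °C; then 1 M HCl to pH 4, 0 °C
Reagents that add atoms: lithium hydroxide, [Li+].[OH-]
Why: Saponification of the ethyl ester followed by mild acidification gives the acid, and aqueous base touches no stereocentre or alkene.

**Compound list**
1 | 4-methylanisole | COc1ccc(C)cc1 | starting material
2 | 1-methoxy-4-methylcyclohexa-1,4-diene | COC1=CCC(C)=CC1 | intermediate
3 | 4-methylcyclohex-3-en-1-one | CC1=CCC(=O)CC1 | intermediate
4 | tert-butyl(dimethyl)[(4-methylcyclohexa-1,3-dien-1-yl)oxy]silane | CC1=CC=C(O[Si](C)(C)C(C)(C)C)CC1 | intermediate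
5 | 3-acryloyl-1,3-oxazolidin-2-one | C=CC(=O)N1CCOC1=O | starting material
6 | endo (1R,2S,4S) Diels–Alder imide | O=C1OCCN1C(=O)[C@H]2C[C@@]3(C)C=C[C@]2(O[Si](C)(C)C(C)(C)C)CC3 | intermediate
7 | (1R,2R,4S) primary alcohol | OC[C@H]1C[C@@]2(C)C=C[C@]1(O[Si](C)(C)C(C)(C)C)CC2 | intermediate
8 | (1R,2S,4S) aldehyde | O=C[C@H]1C[C@@]2(C)C=C[C@]1(O[Si](C)(C)C(C)(C)C)CC2 | intermediate
9 | isopropenylmagnesium bromide | C=C(C)[Mg]Br | starting material
10 | isopropenyl carbinol (carbinol epimers) | C=C(C)C(O)[C@H]1C[C@@]2(C)C=C[C@]1(O[Si](C)(C)C(C)(C)C)CC2 | intermediate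
11 | triethyl orthoacetate | CC(OCC)(OCC)OCC | starting material
12 | mixed ketene acetal of 10 | C=C(OCC)OC(C(C)=C)[C@H]1C[C@@]2(C)C=C[C@]1(O[Si](C)(C)C(C)(C)C)CC2 | intermediate
13 | E-γ,δ-unsaturated ethyl ester | CCOC(=O)CC/C(C)=C/[C@H]1C[C@@]2(C)C=C[C@]1(O[Si](C)(C)C(C)(C)C)CC2 | intermediate
14 | E-γ,δ-unsaturated aldehyde | O=CCC/C(C)=C/[C@H]1C[C@@]2(C)C=C[C@]1(O[Si](C)(C)C(C)(C)C)CC2 | intermediate
15 | isopropyltriphenylphosphonium iodide | CC(C)[P+](c1ccccc1)(c1ccccc1)c1ccccc1.[I-] | starting material
16 | silyl ether of 17 | CC(C)=CCC/C(C)=C/[C@H]1C[C@@]2(C)C=C[C@]1(O[Si](C)(C)C(C)(C)C)CC2 | intermediate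
17 | (1R,2R,4S)-2-[(1E)-2,6-dimethylhepta-1,5-dien-1-yl]-4-methylbicyclo[2.2.2]oct-5-en-1-ol | CC(C)=CCC/C(C)=C/[C@H]1C[C@@]2(C)C=C[C@]1(O)CC2 | intermediate
18 | potassium alkoxide of 17 | CC(C)=CCC/C(C)=C/[C@H]1C[C@@]2(C)C=C[C@]1([O-])CC2.[K+] | intermediate
19 | potassium C6=C7 enolate of 20 | CC(C)=CCC[C@]1(C)C=CC[C@]2(C)CCC([O-])=C[C@H]12.[K+] | intermediate
20 | cis-fused octal-2-en-7-one | CC(C)=CCC[C@]1(C)C=CC[C@]2(C)CCC(=O)C[C@H]12 | intermediate
21 | cis-fused decal-7-one | CC(C)=CCC[C@]1(C)CCC[C@]2(C)CCC(=O)C[C@H]12 | intermediate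
22 | octal-5-en-7-one | CC(C)=CCC[C@]1(C)CCC[C@]2(C)CCC(=O)C=C12 | intermediate
23 | hexal-5,8-dien-7-one | CC(C)=CCC[C@]1(C)CCC[C@]2(C)C=CC(=O)C=C12 | intermediate
24 | but-3-enylmagnesium bromide | C=CCC[Mg]Br | starting material
25 | iodomethane | CI | starting material
26 | bromomagnesium dienolate | CC(C)=CCC[C@]1(C)CCC[C@]2(C)[C@H](CCC=C)C=C(O[Mg]Br)C=C12 | intermediate
27 | 9α-butenyl-8-methyl-octal-5-en-7-one (C8 epimers) | CC(C)=CCC[C@]1(C)CCC[C@]2(C)[C@H](CCC=C)C(C)C(=O)C=C12 | intermediate
28 | lithium C6=C7 enolate of 29 | CC(C)=CCC[C@]1(C)CCC[C@]2(C)[C@H](CCC=C)C(C)C([O-])=C[C@@H]12.[Li+] | intermediate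
29 | trans-fused 9α-butenyl-8-methyl-decal-7-one (C8 epimers) | CC(C)=CCC[C@]1(C)CCC[C@]2(C)[C@H](CCC=C)C(C)C(=O)C[C@@H]12 | intermediate
30 | C7=C8 trimethylsilyl enol ether | CC(C)=CCC[C@]1(C)CCC[C@]2(C)[C@H](CCC=C)C(C)=C(O[Si](C)(C)C)C[C@@H]12 | intermediate
31 | 8β-phenylselanyl ketone | CC(C)=CCC[C@]1(C)CCC[C@]2(C)[C@H](CCC=C)[C@@](C)([Se]c3ccccc3)C(=O)C[C@@H]12 | intermediate
32 | selenoxide of 31 | CC(C)=CCC[C@]1(C)CCC[C@]2(C)[C@H](CCC=C)[C@@](C)([Se](=O)c3ccccc3)C(=O)C[C@@H]12 | intermediate
33 | trans-fused tetrasubstituted octal-8-en-7-one | CC(C)=CCC[C@]1(C)CCC[C@]2(C)C(CCC=C)=C(C)C(=O)C[C@@H]12 | intermediate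
34 | octal-8-en-7β-ol | CC(C)=CCC[C@]1(C)CCC[C@]2(C)C(CCC=C)=C(C)[C@@H](O)C[C@@H]12 | intermediate
35 | pyridinium 7β-sulfate | CC(C)=CCC[C@]1(C)CCC[C@]2(C)C(CCC=C)=C(C)[C@@H](OS(=O)(=O)[O-])C[C@@H]12.c1cc[nH+]cc1 | intermediate
36 | trans-fused 9-butenyl-octal-8-ene | CC(C)=CCC[C@]1(C)CCC[C@]2(C)C(CCC=C)=C(C)CC[C@@H]12 | intermediate
37 | methyl ketone | CC(C)=CCC[C@]1(C)CCC[C@]2(C)C(CCC(C)=O)=C(C)CC[C@@H]12 | intermediate
38 | triethyl phosphonoacetate | CCOC(=O)CP(=O)(OCC)OCC | starting material
39 | ethyl ester of the target | CC(C)=CCC[C@]1(C)CCC[C@]2(C)C(CC/C(C)=C/C(=O)OCC)=C(C)CC[C@@H]12 | intermediate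
40 | lithium carboxylate of the target | CC(C)=CCC[C@]1(C)CCC[C@]2(C)C(CC/C(C)=C/C(=O)[O-])=C(C)CC[C@@H]12.[Li+] | intermediate
41 | CNP0237483.2 | CC(C)=CCC[C@]1(C)CCC[C@]2(C)C(CC/C(C)=C/C(=O)O)=C(C)CC[C@@H]12 | target

**Step count.** The route has 22 steps in total. The longest linear sequence is also 22 steps (1 to 41), because every other component is bought.

**Steps most likely to fail**

**First, step 11.** The alkoxide may open the C2–C7 bond heterolytically to an allyl anion and an enone. These can then undergo cycloreversion or reclose without stereochemical memory. The shift may also stall because the inner methyl group on C4 has to pass the C10 methyl group.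
- The fallback leaves the anionic regime and sets out from silyl ether 16.
- 16 is heated in degassed o-dichlorobenzene (sealed, base-washed glass, about 200 to 220 °C). The neutral siloxy-Cope rearrangement should then give the tert-butyldimethylsilyl enol ether of the cis-octalenone F1.
- n-Bu4NF/AcOH in THF cleaves the enol ether, and the route is rejoined at 20.

**Second, step 17.** Three processes threaten this step: selenenylation on the α face, syn-elimination toward the C8 methyl group instead of C9–H, and attack of selenium electrophiles on the free alkenes. The fallback never has to remove H9. It also bypasses steps 14 to 16. It sets out from dienone 23.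
- Nucleophilic epoxidation (H2O2, NaOH, MeOH, 0 °C) of the less substituted C8=C9 bond gives the 8α,9α-epoxy-octal-5-en-7-one F2.
- Li/NH3 opens the epoxide at C8 and reduces the Δ5-enone in one operation, giving the trans-fused 9α-hydroxy-decal-7-one F3.
- Dess–Martin oxidation gives the 7,9-dione F4.
- K2CO3/MeI in acetone methylates the doubly activated C8 to the 8-methyl-7,9-dione F5.
- HC(OMe)3/TsOH (cat.) in MeOH etherifies the less hindered C7 oxygen to the 7-methoxy-8-methyl-octal-7-en-9-one F6.
- In a Stork–Danheiser sequence, 24 with CeCl3 adds to the C9 carbonyl group to give the tertiary alcohol F7.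
- Dilute HCl hydrolyses and dehydrates F7, and the route is rejoined at 33.

**Third, step 12.** Hydrogen uptake at the neopentyl C2=C3 bond may be slow enough that saturation of the side-chain alkene competes. The fallback masks that alkene and sets out from 20.
- m-CPBA (1 equiv, CH2Cl2, −20 °C) epoxidises the more electron-rich trisubstituted alkene to the side-chain epoxide of the octalenone F8.
- H2 over Pd/C then saturates the only remaining alkene, giving the side-chain epoxide of the decalone F9.
- Iodohydrin formation and reductive elimination (NaI, NaOAc, Zn, AcOH) regenerate the isopropylidene group, which has no geometry to lose. The route is rejoined at 21.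

**Further compounds**
F1 | step 11 | tert-butyldimethylsilyl enol ether of cis-octalenone 20 | CC(C)=CCC[C@]1(C)C=CC[C@]2(C)CCC(O[Si](C)(C)C(C)(C)C)=C[C@H]12
F2 | step 17 | 8α,9α-epoxy-octal-5-en-7-one | CC(C)=CCC[C@]1(C)CCC[C@]2(C)[C@@H]3O[C@@H]3C(=O)C=C12
F3 | step 17 | trans-fused 9α-hydroxy-decal-7-one | CC(C)=CCC[C@]1(C)CCC[C@]2(C)[C@H](O)CC(=O)C[C@@H]12
F4 | step 17 | trans-fused decal-7,9-dione | CC(C)=CCC[C@]1(C)CCC[C@]2(C)C(=O)CC(=O)C[C@@H]12
F5 | step 17 | trans-fused 8-methyl-decal-7,9-dione | CC(C)=CCC[C@]1(C)CCC[C@]2(C)C(=O)C(C)C(=O)C[C@@H]12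
F6 | step 17 | trans-fused 7-methoxy-8-methyl-octal-7-en-9-one | CC(C)=CCC[C@]1(C)CCC[C@]2(C)C(=O)C(C)=C(OC)C[C@@H]12
F7 | step 17 | 9-(but-3-enyl)-7-methoxy-8-methyl-octal-7-en-9-ol | CC(C)=CCC[C@]1(C)CCC[C@]2(C)C(O)(CCC=C)C(C)=C(OC)C[C@@H]12
F8 | step 12 | side-chain epoxide of octalenone 20 | CC1(C)OC1CC[C@]2(C)C=CC[C@]3(C)CCC(=O)C[C@H]23
F9 | step 12 | side-chain epoxide of decalone 21 | CC1(C)OC1CC[C@]2(C)CCC[C@]3(C)CCC(=O)C[C@H]23
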